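Everything rests on cutting the aryl ketone bond C4–C4a of the pyranone ring. In ring A, C4a lies between C8a (bearing O1) and the oxygenated C5. In a 2,5-dioxygenated aryl ether it is therefore the only free ortho carbon, and two ortho oxygens activate it. An enantioenriched β-lactone acts as a 1,3-dielectrophile. Its alkyl C–O carbon first etherifies 2,5-dimethoxyphenoxide with inversion, which sets C2. The carboxyl group released then acylates C4a in the key Friedel–Crafts ring closure. The precursor of that step is an open-chain (R)-3-aryloxy acid that already carries the Z-alkene. Double O-demethylation completes a four-step route.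

Key step: step 3

Assumption: 1, 2 and 5 are bought (1 is a commercial moth pheromone component), the ligand of step 1 is a catalyst component made separately from L-valinol and not counted, and chromanone numbering (O1 to C8a, ring A = benzene ring) is used throughout.

Step 1
Reactants: 1 (Z)-octadec-13-enal; 2 acetyl bromide
Product: 4 (4S)-4-[(12Z)-heptadec-12-en-1-yl]oxetan-2-one, via ketene 3 (not isolated)
Conditions: AlMe3 (10 mol %), N-benzyl-N,N-bis[(2S)-3-methyl-2-(trifluoromethylsulfonylamino)butyl]amine (10 mol %), i-Pr2NEt (1.7 equiv), 2 (1.9 equiv), CH2Cl2, −50 °C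
Reagents that add atoms: none
Why: Catalytic asymmetric acyl halide–aldehyde cyclocondensation (formal ketene–aldehyde [2+2] cycloaddition), in which the chiral aluminium triamine complex binds the unbranched aldehyde and shields one face, so that ketene made in situ should add to give the (S)-β-lactone while the remote isolated alkene stays inert at −50 °C.

Step 2
Reactants: 4 (4S)-4-[(12Z)-heptadec-12-en-1-yl]oxetan-2-one; 5 2,5-dimethoxyphenol
Product: 7 (3R,15Z)-3-(2,5-dimethoxyphenoxy)icos-15-enoic acid, via sodium 2,5-dimethoxyphenoxide 6 (not isolated)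
Conditions: 5 (1.3 equiv), NaH (1.3 equiv), DMF, 0 °C; then 4, 0 → 40 °C; 1 M HCl work-up
Reagents that add atoms: sodium hydride, [Na+].[H-] (its sodium is kept only in 6)
Why: SN2 alkyl–oxygen cleavage of a β-lactone by a phenoxide, in which strain release lets the phenoxide attack C4 of the lactone from the rear, so that the (S)-centre should be inverted to the (R)-aryl ether and the carboxyl group is freed for the ring closure.

Step 3
Reactants: 7 (3R,15Z)-3-(2,5-dimethoxyphenoxy)icos-15-enoic acid
Product: 9 (2R)-2-[(12Z)-heptadec-12-en-1-yl]-5,8-dimethoxy-2,3-dihydro-4H-chromen-4-one, via acyl trifluoroacetate 8 (not isolated)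
Conditions: (CF3CO)2O (3 equiv), CH2Cl2 (0.05 M), 0 °C → rt
Reagents that add atoms: trifluoroacetic anhydride, O=C(OC(=O)C(F)(F)F)C(F)(F)F (its CF3CO group is kept only in 8)
Why: Intramolecular Friedel–Crafts acylation: 7 and (CF3CO)2O give mixed anhydride 8, whose acyl carbon (future C4) is attacked by aryl carbon C6 (future C4a), and loss of the ring proton as CF3CO2H restores ring A. The closest known reaction type is the cyclodehydration of 3-aryloxyalkanoic acids to chroman-4-ones. The pyranone ring closes in the 6-exo-trig mode at the acyl C=O. No stereocentre is formed; C2 is only carried through, and the absence of base and of strong acid should keep β-elimination of the aryloxide, the only racemisation path, slow. Site selectivity lies in the substrate: the second ortho carbon bears OMe, the three-atom tether reaches no other position, and C4a is activated by two ortho oxygens (O1 and the C5 methoxy group). Chemoselectivity over the Z-alkene rests on the weak acidity of dilute CF3CO2H in CH2Cl2.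

Step 4
Reactants: 9 (2R)-2-[(12Z)-heptadec-12-en-1-yl]-5,8-dimethoxy-2,3-dihydro-4H-chromen-4-one
Product: 10 (2R)-2-[(12Z)-heptadec-12-en-1-yl]-5,8-dihydroxy-2,3-dihydro-4H-chromen-4-one
Conditions: BBr3 (3.5 equiv), CH2Cl2, −78 → 0 °C, argon; then ice-water
Reagents that add atoms: none
Why: Lewis acid cleavage of aryl methyl ethers, in which BBr3 binds each methoxy oxygen (the C5 one chelated to the C4 carbonyl) and bromide removes the methyl group by SN2, while the vinylogous-ester oxygen O1, the secondary C2–O bond and the isolated alkene should stay untouched at or below 0 °C.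

Compound list
1 | (Z)-octadec-13-enal | CCCC/C=C\CCCCCCCCCCCC=O | starting material
2 | acetyl bromide | CC(=O)Br | starting material
3 | ketene | C=C=O | intermediate
4 | (4S)-4-[(12Z)-heptadec-12-en-1-yl]oxetan-2-one | CCCC/C=C\CCCCCCCCCCC[C@H]1CC(=O)O1 | intermediate
5 | 2,5-dimethoxyphenol | COc1ccc(OC)c(O)c1 | starting material
6 | sodium 2,5-dimethoxyphenoxide | [Na+].[O-]c1cc(OC)ccc1OC | intermediate
7 | (3R,15Z)-3-(2,5-dimethoxyphenoxy)icos-15-enoic acid | CCCC/C=C\CCCCCCCCCCC[C@H](CC(=O)O)Oc1cc(OC)ccc1OC | intermediate
8 | (3R,15Z)-3-(2,5-dimethoxyphenoxy)icos-15-enoic trifluoroacetic anhydride | CCCC/C=C\CCCCCCCCCCC[C@H](CC(=O)OC(=O)C(F)(F)F)Oc1cc(OC)ccc1OC | intermediate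
9 | (2R)-2-[(12Z)-heptadec-12-en-1-yl]-5,8-dimethoxy-2,3-dihydro-4H-chromen-4-one | CCCC/C=C\CCCCCCCCCCC[C@@H]1CC(=O)c2c(OC)ccc(OC)c2O1 | intermediate
10 | (2R)-2-[(12Z)-heptadec-12-en-1-yl]-5,8-dihydroxy-2,3-dihydro-4H-chromen-4-one | CCCC/C=C\CCCCCCCCCCC[C@@H]1CC(=O)c2c(O)ccc(O)c2O1 | target

Total step count: 4. Longest linear sequence: 4.

Steps most likely to fail

1. Step 2. Attack of the phenoxide at the acyl carbon, or deprotonation at C3 with ring-opening elimination, may outrun the SN2 opening. The fallback replaces lactone alkylation by Mitsunobu etherification.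
   - It sets out from 4. Methanolysis (MeOH, cat. K2CO3, 0 °C) opens the acyl–oxygen bond with retention to methyl (3S,15Z)-3-hydroxyicos-15-enoate F1.
   - A Mitsunobu reaction with 5 (PPh3, DIAD, toluene, 0 °C) inverts C3 to methyl (3R,15Z)-3-(2,5-dimethoxyphenoxy)icos-15-enoate F2.
   - Neutral ester cleavage with Me3SnOH (1,2-dichloroethane, 70 °C) comes back to the route at 7.

2. Step 3. Slow acylation at the hindered carbon between two oxygens may let two side processes compete: β-elimination of the aryloxide with erosion of enantiopurity, and trifluoroacetylation of ring A. The fallback uses an aldehyde-level electrophile followed by oxidation.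
   - It sets out from 7. Carbonyldiimidazole, then i-Bu2AlH (CH2Cl2, −78 °C), gives (3R,15Z)-3-(2,5-dimethoxyphenoxy)icos-15-enal F3.
   - SnCl4-promoted intramolecular hydroxyalkylation (CH2Cl2, −78 °C) closes the same C4–C4a bond to (2R)-2-[(12Z)-heptadec-12-en-1-yl]-5,8-dimethoxychroman-4-ol F4, as a mixture of C4 epimers.
   - Dess–Martin periodinane converges both epimers on 9.

3. Step 4. Two things may go wrong: hydrobromination or geometric scrambling of the alkene by adventitious HBr, and Lewis acid-induced opening at O1–C2 with racemisation. The fallback replaces Lewis-acidic demethylation by oxidative demethylation.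
   - It sets out from 9. (NH4)2Ce(NO3)6 (MeCN/H2O, 0 °C) gives (2R)-2-[(12Z)-heptadec-12-en-1-yl]-2,3-dihydrochromene-4,5,8-trione F5.
   - This quinone is reduced at once with aqueous Na2S2O4, before it can tautomerise, to come back at 10.

Further compounds
F1 | step 2 | methyl (3S,15Z)-3-hydroxyicos-15-enoate | CCCC/C=C\CCCCCCCCCCC[C@H](O)CC(=O)OC
F2 | step 2 | methyl (3R,15Z)-3-(2,5-dimethoxyphenoxy)icos-15-enoate | CCCC/C=C\CCCCCCCCCCC[C@H](CC(=O)OC)Oc1cc(OC)ccc1OC
F3 | step 3 | (3R,15Z)-3-(2,5-dimethoxyphenoxy)icos-15-enal | CCCC/C=C\CCCCCCCCCCC[C@H](CC=O)Oc1cc(OC)ccc1OC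
F4 | step 3 | (2R)-2-[(12Z)-heptadec-12-en-1-yl]-5,8-dimethoxychroman-4-ol (C4 epimers) | CCCC/C=C\CCCCCCCCCCC[C@@H]1CC(O)c2c(OC)ccc(OC)c2O1
F5 | step 4 | (2R)-2-[(12Z)-heptadec-12-en-1-yl]-2,3-dihydrochromene-4,5,8-trione | CCCC/C=C\CCCCCCCCCCC[C@@H]1CC(=O)C2=C(O1)C(=O)C=CC2=O
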